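**Plan**

- Retrosynthetic cuts: first the O–CH3 bond of a methyl-protected phenol, then the three pyrrole C–Br bonds (C3, C4, C5), then the pyrrole N1–C5 bond, and finally the C2–N1 and C2–C3 bonds at the benzylic carbon.
- Enabling feature: in the pyrrole ring, N1 sits on the aryl-bearing C2 and C5 is the ring terminus, so N1/C2–C3–C4≡C5 maps onto a 1-aryl homopropargyl azide whose inner azide nitrogen and terminal alkyne carbon are 5-endo related.
- Forward: 3,5-dibromosalicylaldehyde (both aryl bromines already in place) is O-methylated, propargylated at the formyl carbon (C2–C3) and converted to the benzylic azide (C2–N1).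
- The pyrrole, the only ring built, is closed at N1–C5 by gold(I) catalysis with loss of N2; NBS then installs the three pyrrole bromines and BBr3 frees the phenol.
- Stereochemistry: the target has no stereocentre; the single stereocentre on the way (benzylic C2 in 4–7) is made racemic and erased on aromatisation.

Key step: step 4

Remark: the target SMILES carries no stereodescriptor and the molecule is achiral (no stereocentre, freely rotating aryl–pyrrole axis), so "single enantiomer" is taken to mean the constitution given.

**Route**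

Step 1
Reactants: 1 3,5-dibromosalicylaldehyde
Product: 2 3,5-dibromo-2-methoxybenzaldehyde
Conditions: MeI (1.5 equiv), K2CO3 (2 equiv), DMF, rt
Reagents that add atoms: iodomethane, CI
Why: Williamson ether synthesis, in which carbonate deprotonates the acidic phenol and the phenoxide is O-methylated by iodomethane (SN2), the aldehyde and aryl bromides being inert.

Step 2
Reactants: 2 3,5-dibromo-2-methoxybenzaldehyde; 3 propargyl bromide
Product: 5 rac-1-(3,5-dibromo-2-methoxyphenyl)but-3-yn-1-ol, via bromozinc alkoxide 4 (not isolated)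
Conditions: Zn dust (2 equiv), 3 (1.5 equiv), THF, 0 °C → rt; then 1 M HCl
Reagents that add atoms: propargyl bromide (3), C#CCBr
Why: Barbier-type propargylation, in which zinc inserts into the C–Br bond of 3 and the allenylzinc bromide adds to the aldehyde through its γ-carbon (SE2′) to give alkoxide 4, protonated on work-up; zinc dust should not insert into the aryl C–Br bonds at this temperature, and the carbinol centre is formed racemic, which is of no consequence because it becomes sp2 in step 4.

Step 3
Reactants: 5 rac-1-(3,5-dibromo-2-methoxyphenyl)but-3-yn-1-ol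
Product: 7 rac-1-(1-azidobut-3-yn-1-yl)-3,5-dibromo-2-methoxybenzene, via benzylic diphenyl phosphate 6 (not isolated)
Conditions: DPPA (1.2 equiv), DBU (1.3 equiv), toluene, 0 °C → rt
Reagents that add atoms: diphenylphosphoryl azide (DPPA), [N-]=[N+]=NP(=O)(Oc1ccccc1)Oc1ccccc1
Why: phosphoryl azide (Thompson-type) azidation of a benzylic alcohol, in which DBU-mediated O-phosphorylation gives 6 and its diphenyl phosphate is displaced at the benzylic carbon by the azide ion pair released in the same flask (SN2), the electron-poor dibromoaryl ring disfavouring ionisation; the configuration of this racemic centre is irrelevant.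

Step 4
Reactants: 7 rac-1-(1-azidobut-3-yn-1-yl)-3,5-dibromo-2-methoxybenzene
Product: 9 2-(3,5-dibromo-2-methoxyphenyl)-1H-pyrrole, via 2H-pyrrole 8 (not isolated)
Conditions: (dppm)Au2Cl2 (2.5 mol%), AgSbF6 (5 mol%), dry CH2Cl2, 35 °C
Reagents that add atoms: none
Why: Cationic gold(I) binds the terminal alkyne of 7, the carbon-bound azide nitrogen attacks the terminal alkyne carbon to form N1–C5 and a cyclic vinylgold aminodiazonium species, back-donation from gold expels N2 to leave a gold carbenoid at C4, and a 1,2-hydrogen shift from C3 releases the catalyst and 2H-pyrrole 8, which tautomerises to the aromatic 1H-pyrrole 9. The closest known reaction type is the gold(I)-catalysed intramolecular acetylenic Schmidt reaction of homopropargyl azides. The one ring formed is closed in the 5-endo-dig mode. No stereocentre is created, and the racemic azide-bearing carbon C2 becomes sp2. The step needs attack by the inner azide nitrogen in preference to intermolecular cycloaddition or alkyne hydration, which the two-carbon tether between C2 and the alkyne together with dry, dilute conditions should secure. The aryl bromides and the methyl ether are not expected to engage the π-acid, and the nitrogen arrives unprotected at the pyrrole oxidation level without any oxidant.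

Step 5
Reactants: 9 2-(3,5-dibromo-2-methoxyphenyl)-1H-pyrrole
Product: 12 2,3,4-tribromo-5-(3,5-dibromo-2-methoxyphenyl)-1H-pyrrole, via 5-bromopyrrole 10 (not isolated), via 4,5-dibromopyrrole 11 (not isolated)
Conditions: NBS (3.05 equiv), THF, −78 °C → 0 °C, dark
Reagents that add atoms: N-bromosuccinimide, O=C1CCC(=O)N1Br
Why: electrophilic aromatic bromination of an electron-rich NH-pyrrole with NBS, expected to take the α-position C5 first and then the two β-positions; the anisole ring should stay untouched because its two free positions are meta to OMe and flanked by bromine.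

Step 6
Reactants: 12 2,3,4-tribromo-5-(3,5-dibromo-2-methoxyphenyl)-1H-pyrrole
Product: 14 pentabromopseudilin, via aryloxydibromoborane 13 (not isolated)
Conditions: BBr3 (3 equiv), CH2Cl2, −78 °C → rt; then H2O, 0 °C
Reagents that add atoms: none
Why: Lewis-acid aryl methyl ether cleavage, in which BBr3 coordinates the anisole oxygen, bromide removes the methyl group by SN2 to give aryloxyborane 13, and water hydrolyses the B–O bond to the phenol; the electron-poor tribromopyrrole and the aryl C–Br bonds should be stable to BBr3.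

**Compound list**

1 | 3,5-dibromosalicylaldehyde (3,5-dibromo-2-hydroxybenzaldehyde) | O=Cc1cc(Br)cc(Br)c1O | starting material
2 | 3,5-dibromo-2-methoxybenzaldehyde | COc1c(Br)cc(Br)cc1C=O | intermediate
3 | propargyl bromide (3-bromoprop-1-yne) | C#CCBr | starting material
4 | bromozinc 1-(3,5-dibromo-2-methoxyphenyl)but-3-yn-1-olate (racemic) | COc1c(Br)cc(Br)cc1C(O[Zn]Br)CC#C | intermediate (not isolated)
5 | rac-1-(3,5-dibromo-2-methoxyphenyl)but-3-yn-1-ol | COc1c(Br)cc(Br)cc1C(O)CC#C | intermediate
6 | rac-1-(3,5-dibromo-2-methoxyphenyl)but-3-yn-1-yl diphenyl phosphate | COc1c(Br)cc(Br)cc1C(CC#C)OP(=O)(Oc1ccccc1)Oc1ccccc1 | intermediate (not isolated)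
7 | rac-1-(1-azidobut-3-yn-1-yl)-3,5-dibromo-2-methoxybenzene | COc1c(Br)cc(Br)cc1C(CC#C)N=[N+]=[N-] | intermediate
8 | rac-2-(3,5-dibromo-2-methoxyphenyl)-2H-pyrrole | COc1c(Br)cc(Br)cc1C1C=CC=N1 | intermediate (not isolated)
9 | 2-(3,5-dibromo-2-methoxyphenyl)-1H-pyrrole | COc1c(Br)cc(Br)cc1-c1ccc[nH]1 | intermediate
10 | 2-bromo-5-(3,5-dibromo-2-methoxyphenyl)-1H-pyrrole | COc1c(Br)cc(Br)cc1-c1ccc(Br)[nH]1 | intermediate (not isolated)
11 | 2,3-dibromo-5-(3,5-dibromo-2-methoxyphenyl)-1H-pyrrole | COc1c(Br)cc(Br)cc1-c1cc(Br)c(Br)[nH]1 | intermediate (not isolated)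
12 | 2,3,4-tribromo-5-(3,5-dibromo-2-methoxyphenyl)-1H-pyrrole | COc1c(Br)cc(Br)cc1-c1[nH]c(Br)c(Br)c1Br | intermediate
13 | dibromo[2,4-dibromo-6-(3,4,5-tribromo-1H-pyrrol-2-yl)phenoxy]borane | BrB(Br)Oc1c(Br)cc(Br)cc1-c1[nH]c(Br)c(Br)c1Br | intermediate (not isolated)
14 | pentabromopseudilin, 2,4-dibromo-6-(3,4,5-tribromo-1H-pyrrol-2-yl)phenol | Oc1c(Br)cc(Br)cc1-c1[nH]c(Br)c(Br)c1Br | target

**Step count**

Total steps: 6. Longest linear sequence: 6 steps (1 → 2 → 5 → 7 → 9 → 12 → 14).

**Steps most likely to fail, with fallbacks**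

Step 4. The terminal alkyne may deactivate the catalyst by forming gold acetylide or digold species, or cyclisation may be slow enough that alkyne hydration or decomposition of the benzylic azide competes. The fallback abandons the azide closure for a Paal–Knorr ring synthesis and sets out from aldehyde 2. Addition of commercial [2-(1,3-dioxolan-2-yl)ethyl]magnesium bromide in THF at −78 → 0 °C should give bromomagnesium 1-(3,5-dibromo-2-methoxyphenyl)-3-(1,3-dioxolan-2-yl)propan-1-olate F1. Quenching with aqueous NH4Cl should release 1-(3,5-dibromo-2-methoxyphenyl)-3-(1,3-dioxolan-2-yl)propan-1-ol F2. Dess–Martin oxidation (NaHCO3, CH2Cl2) should then give 1-(3,5-dibromo-2-methoxyphenyl)-3-(1,3-dioxolan-2-yl)propan-1-one F3. Heating F3 with NH4OAc in aqueous acetic acid should unmask 4-(3,5-dibromo-2-methoxyphenyl)-4-oxobutanal F4 in the flask, which condenses with ammonia to the pyrrole. The fallback rejoins the route at 9.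

Step 3. The benzylic phosphate may undergo E2 elimination to the conjugated enyne, or substitution at the ortho-substituted benzylic carbon may stall. The fallback brings in nitrogen by imine addition and diazo transfer instead of substitution, and sets out from aldehyde 2. Condensation with racemic 2-methylpropane-2-sulfinamide (Ti(OEt)4, THF) should give (E)-N-(3,5-dibromo-2-methoxybenzylidene)-2-methylpropane-2-sulfinamide F5. Zinc-mediated propargylation with 3 in THF should give bromozinc N-[1-(3,5-dibromo-2-methoxyphenyl)but-3-yn-1-yl]-2-methylpropane-2-sulfinamidate F6. Aqueous NH4Cl work-up should release N-[1-(3,5-dibromo-2-methoxyphenyl)but-3-yn-1-yl]-2-methylpropane-2-sulfinamide F7 as a mixture of diastereomers, which does not matter here. HCl in methanol followed by basification should give 1-(3,5-dibromo-2-methoxyphenyl)but-3-yn-1-amine F8. Copper-free diazo transfer with imidazole-1-sulfonyl azide hydrogen sulfate and K2CO3 in methanol should convert the amine to the azide, copper being left out so the terminal alkyne cannot enter an azide–alkyne cycloaddition. The fallback rejoins the route at 7.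

Step 5. Bromination may stop short at the hindered C3 next to the ortho-substituted aryl ring, or NBS may oxidatively degrade the electron-rich pyrrole. The fallback inverts the endgame and sets out from pyrrole 9. BBr3 in CH2Cl2 at −78 → 0 °C should give dibromo[2,4-dibromo-6-(1H-pyrrol-2-yl)phenoxy]borane F9, hydrolysed on aqueous work-up to 2,4-dibromo-6-(1H-pyrrol-2-yl)phenol F10. Pyridinium tribromide (3 equiv) in ethanol at 0 °C should then brominate the hydrogen-bonded phenol–pyrrole through 2,4-dibromo-6-(5-bromo-1H-pyrrol-2-yl)phenol F11 and 2,4-dibromo-6-(4,5-dibromo-1H-pyrrol-2-yl)phenol F12. The fallback rejoins the route at target 14.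

**Further compounds**

F1 | step 4 | bromomagnesium 1-(3,5-dibromo-2-methoxyphenyl)-3-(1,3-dioxolan-2-yl)propan-1-olate | COc1c(Br)cc(Br)cc1C(O[Mg]Br)CCC1OCCO1
F2 | step 4 | 1-(3,5-dibromo-2-methoxyphenyl)-3-(1,3-dioxolan-2-yl)propan-1-ol | COc1c(Br)cc(Br)cc1C(O)CCC1OCCO1
F3 | step 4 | 1-(3,5-dibromo-2-methoxyphenyl)-3-(1,3-dioxolan-2-yl)propan-1-one | COc1c(Br)cc(Br)cc1C(=O)CCC1OCCO1
F4 | step 4 | 4-(3,5-dibromo-2-methoxyphenyl)-4-oxobutanal | COc1c(Br)cc(Br)cc1C(=O)CCC=O
F5 | step 3 | (E)-N-(3,5-dibromo-2-methoxybenzylidene)-2-methylpropane-2-sulfinamide | COc1c(Br)cc(Br)cc1/C=N/S(=O)C(C)(C)C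
F6 | step 3 | bromozinc N-[1-(3,5-dibromo-2-methoxyphenyl)but-3-yn-1-yl]-2-methylpropane-2-sulfinamidate | COc1c(Br)cc(Br)cc1C(CC#C)N([Zn]Br)S(=O)C(C)(C)C
F7 | step 3 | N-[1-(3,5-dibromo-2-methoxyphenyl)but-3-yn-1-yl]-2-methylpropane-2-sulfinamide | COc1c(Br)cc(Br)cc1C(CC#C)NS(=O)C(C)(C)C
F8 | step 3 | 1-(3,5-dibromo-2-methoxyphenyl)but-3-yn-1-amine | COc1c(Br)cc(Br)cc1C(N)CC#C
F9 | step 5 | dibromo[2,4-dibromo-6-(1H-pyrrol-2-yl)phenoxy]borane | BrB(Br)Oc1c(Br)cc(Br)cc1-c1ccc[nH]1
F10 | step 5 | 2,4-dibromo-6-(1H-pyrrol-2-yl)phenol | Oc1c(Br)cc(Br)cc1-c1ccc[nH]1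
F11 | step 5 | 2,4-dibromo-6-(5-bromo-1H-pyrrol-2-yl)phenol | Oc1c(Br)cc(Br)cc1-c1ccc(Br)[nH]1
F12 | step 5 | 2,4-dibromo-6-(4,5-dibromo-1H-pyrrol-2-yl)phenol | Oc1c(Br)cc(Br)cc1-c1cc(Br)c(Br)[nH]1
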